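**Retrosynthetic overview**

1. Numbering: the single 14-membered carbocycle (ring A) is C1(CH3)=C2–C3–C4=C5(CH3)–C6–C7–C8(OH)–C9–C10–C11(CH3)=C12–C13–C14; the side chain on C8 is C15(CH3)–C16–C17–C18=C19(CH3)–C20(OH).
2. Feature used: the skipped diene C1=C2–C3H2–C4=C5, where methylene C3 lies between the Z alkene C1=C2 and the E alkene C4=C5 that carries its methyl on C5. This is the pattern left when a CH3–Al bond adds syn to a terminal alkyne C4≡C5 and C4 is then allylated at C3.
3. Disconnections: ring A is opened at C13–C14 (C13 sulfonyl carbanion + C14 allylic bromide); then C3–C4 and C5–CH3 are cut (alkyne 27 + Me3Al 20 + (Z)-allylic chloride 33).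
4. Alkyne 27: C6–C7 from allenylmagnesium bromide and the C7–C8 epoxide 23; C8/C15 from Sharpless epoxidation of (Z)-allylic alcohol 18 and Me3Al opening at C15; 18 from a Z-selective Wittig reaction of α-silyloxy ketone 9 with the ylide of salt 15; chloride 33 by Still–Gennari olefination.
5. Ring order: everything is acyclic up to step 27, where ring A is closed; desulfonylation and desilylation follow.

Key step: step 22

Remark: the oxygens are masked as C13–OPMB, C14–OTBS (primary), C8–OTBS (tertiary) and C20–OTBDPS so that they can be unmasked in that order. Large intermediates are described with the target numbering; the CIP letter at C8 changes with its substituents although its spatial arrangement is fixed from 21 onward.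

**Route**

Step 1
Reactants: 1 2-[(4-methoxybenzyl)oxy]acetaldehyde; 2 isopropenylmagnesium bromide
Product: 3 1-[(4-methoxybenzyl)oxy]-3-methylbut-3-en-2-ol (racemic)
Conditions: THF, −78 → 0 °C; aq. NH4Cl
Reagents that add atoms: none
Why: Grignard addition of an alkenylmagnesium halide to an aldehyde; the carbinol centre is left racemic because it is destroyed in step 2.

Step 2
Reactants: 3 allylic alcohol; 4 triethyl orthoacetate
Product: 5 ethyl (E)-6-[(4-methoxybenzyl)oxy]-4-methylhex-4-enoate
Conditions: EtCO2H (cat.), 140 °C, EtOH distilled off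
Reagents that add atoms: none
Why: Johnson–Claisen rearrangement through a chair transition state with the CH2OPMB group equatorial should form the C9–C10 bond and the E C11=C12 alkene.

Step 3
Reactants: 5 ester
Product: 6 (E)-6-[(4-methoxybenzyl)oxy]-4-methylhex-4-enal
Conditions: i-Bu2AlH (1.05 equiv), CH2Cl2, −78 °C; Rochelle salt
Reagents that add atoms: none
Why: Partial ester reduction stops at the aluminium hemiacetal at −78 °C and gives the aldehyde on work-up; the PMB ether and the alkene are inert.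

Step 4
Reactants: 6 aldehyde; 7 paraformaldehyde
Product: 8 (E)-1-hydroxy-7-[(4-methoxybenzyl)oxy]-5-methylhept-5-en-2-one
Conditions: 3-ethylbenzothiazolium bromide (10 mol%), Et3N (10 mol%), EtOH, 60 °C
Reagents that add atoms: none
Why: Thiazolium (N-heterocyclic carbene) catalysed crossed acyloin condensation, in which the Breslow intermediate of the aliphatic aldehyde adds to the more electrophilic formaldehyde, a known hydroxymethylation that forms the C7–C8 bond.

Step 5
Reactants: 8 hydroxy ketone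
Product: 9 (E)-1-[(tert-butyldimethylsilyl)oxy]-7-[(4-methoxybenzyl)oxy]-5-methylhept-5-en-2-one
Conditions: TBSCl, imidazole, CH2Cl2, 0 °C → rt
Reagents that add atoms: tert-butyldimethylsilyl chloride, CC(C)(C)[Si](C)(C)Cl
Why: Standard silylation of a primary alcohol, which also stops the α-hydroxy ketone from dimerising.

Step 6
Reactants: 10 5-bromopent-1-ene; 11 methacrolein
Product: 12 (E)-6-bromo-2-methylhex-2-enal
Conditions: second-generation Grubbs catalyst (3 mol%), 11 in excess, CH2Cl2, 40 °C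
Reagents that add atoms: none
Why: Olefin cross-metathesis of a terminal alkene with an α-substituted acrolein is known to give the E 2-methyl-2-enal (C18=C19) with loss of ethylene.

Step 7
Reactants: 12 enal
Product: 13 (E)-6-bromo-2-methylhex-2-en-1-ol
Conditions: NaBH4, CeCl3·7H2O, MeOH, 0 °C
Reagents that add atoms: none
Why: Luche reduction gives 1,2-reduction of the enal without touching the primary bromide.

Step 8
Reactants: 13 allylic alcohol
Product: 14 {[(E)-6-bromo-2-methylhex-2-en-1-yl]oxy}(tert-butyl)diphenylsilane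
Conditions: TBDPSCl, imidazole, CH2Cl2, rt
Reagents that add atoms: tert-butyldiphenylsilyl chloride, CC(C)(C)[Si](Cl)(c1ccccc1)c1ccccc1
Why: Silylation of the primary allylic alcohol (C20) with the robust group that is kept to the last step.

Step 9
Reactants: 14 bromide
Product: 15 {(E)-6-[(tert-butyldiphenylsilyl)oxy]-5-methylhex-4-en-1-yl}triphenylphosphonium bromide
Conditions: PPh3, MeCN, reflux
Reagents that add atoms: triphenylphosphine, c1ccc(cc1)P(c1ccccc1)c1ccccc1
Why: SN2 quaternisation of triphenylphosphine by a primary alkyl bromide.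

Step 10
Reactants: 15 phosphonium bromide; 9 α-silyloxy ketone
Product: 17 (8Z,11E,18E)-triene (C7-OTBS; C13-OPMB; C20-OTBDPS), via phosphorus ylide 16 (not isolated)
Conditions: KN(SiMe3)2, THF, −78 → 0 °C; then 9, −78 °C → rt
Reagents that add atoms: none
Why: Wittig reaction of a non-stabilised ylide with an α-silyloxy ketone is a known Z-selective route to trisubstituted allylic ethers, placing the alkoxymethyl group cis to the ylide chain (C7 cis to C16) as the C8/C15 relationship requires.

Step 11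
Reactants: 17 silyl ether
Product: 18 (Z)-allylic alcohol (C7-OH; C13-OPMB; C20-OTBDPS)
Conditions: camphorsulfonic acid (10 mol%), MeOH/CH2Cl2, 0 °C
Reagents that add atoms: none
Why: Acid-catalysed methanolysis removes the primary TBS ether much faster than the primary TBDPS ether, and the PMB ether is stable.

Step 12
Reactants: 18 (Z)-allylic alcohol
Product: 19 (8R,15S)-C8,C15-epoxy alcohol
Conditions: Ti(OiPr)4 (20 mol%), D-(−)-diethyl tartrate (24 mol%), t-BuOOH, 4 Å MS, CH2Cl2, −20 °C
Reagents that add atoms: tert-butyl hydroperoxide, CC(C)(C)OO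
Why: Sharpless asymmetric epoxidation acts only on the free allylic alcohol, and with D-(−)-diethyl tartrate the oxygen should be delivered to the face that gives the (8R,15S)-epoxide (reagent control by the tartrate ligand).

Step 13
Reactants: 19 epoxy alcohol; 20 trimethylaluminium
Product: 21 (8S,15R)-C7,C8-diol carrying the C15 methyl group
Conditions: 20 (3 equiv), CH2Cl2/hexane, −20 → 0 °C; Rochelle salt
Reagents that add atoms: none
Why: The aluminium alkoxide of the 2,3-epoxy alcohol directs methyl transfer to the distal epoxide carbon C15 with inversion while the fully substituted C8 keeps its C–O bond, which sets the C15 methyl centre relative to the C8 oxygen and gives the 1,2-diol.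

Step 14
Reactants: 21 diol
Product: 23 (8S,15R)-C7,C8-epoxide, via monotosylate 22 (not isolated)
Conditions: TsCl, Et3N, DMAP (cat.), CH2Cl2, 0 °C; then K2CO3, MeOH, rt
Reagents that add atoms: none
Why: Selective sulfonylation of the primary hydroxyl and Williamson ring closure by the tertiary alkoxide give the terminal epoxide without touching either stereocentre.

Step 15
Reactants: 23 epoxide; 24 propargyl bromide
Product: 26 (8S,15R)-alkynol HC4≡C5–C6–C7–C8(OH), via allenylmagnesium bromide 25 (not isolated)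
Conditions: 24, Mg, HgCl2 (cat.), Et2O, 0 °C; then 23, −20 → 0 °C; aq. NH4Cl
Reagents that add atoms: none
Why: Allenylmagnesium bromide opens the 2,2-disubstituted epoxide at its CH2 terminus C7 in an SE2′ sense, forming the C6–C7 bond and the terminal alkyne with the C8–O bond untouched.

Step 16
Reactants: 26 alkynol
Product: 27 alkyne (C8-OTBS; C13-OPMB; C20-OTBDPS)
Conditions: TBSOTf, 2,6-lutidine, CH2Cl2, 0 °C → rt
Reagents that add atoms: tert-butyldimethylsilyl trifluoromethanesulfonate, CC(C)(C)[Si](C)(C)OS(=O)(=O)C(F)(F)F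
Why: Silyl triflate silylation of a hindered tertiary alcohol; the tertiary TBS ether is chosen because it survives the later cleavage of the primary TBS ether at C14.

Step 17
Reactants: 1 2-[(4-methoxybenzyl)oxy]acetaldehyde; 28 methyl 2-[bis(2,2,2-trifluoroethoxy)phosphoryl]propanoate
Product: 29 methyl (Z)-4-[(4-methoxybenzyl)oxy]-2-methylbut-2-enoate
Conditions: KN(SiMe3)2, 18-crown-6, THF, −78 °C
Reagents that add atoms: none
Why: Still–Gennari olefination with the bis(trifluoroethyl) phosphonate under dissociating conditions gives the kinetic Z enoate (C1=C2).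

Step 18
Reactants: 29 enoate
Product: 30 (Z)-4-[(4-methoxybenzyl)oxy]-2-methylbut-2-en-1-ol
Conditions: i-Bu2AlH (2.2 equiv), CH2Cl2, −78 °C; Rochelle salt
Reagents that add atoms: none
Why: Hydride reduction of the enoate to the allylic alcohol leaves the Z alkene intact, and the masked C3 oxygen cannot lactonise.

Step 19
Reactants: 30 allylic alcohol
Product: 31 tert-butyl{[(Z)-4-[(4-methoxybenzyl)oxy]-2-methylbut-2-en-1-yl]oxy}dimethylsilane
Conditions: TBSCl, imidazole, CH2Cl2, rt
Reagents that add atoms: tert-butyldimethylsilyl chloride, CC(C)(C)[Si](C)(C)Cl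
Why: Standard silylation of the primary allylic alcohol (C14).

Step 20
Reactants: 31 PMB ether
Product: 32 (Z)-4-[(tert-butyldimethylsilyl)oxy]-3-methylbut-2-en-1-ol
Conditions: DDQ, CH2Cl2/pH 7 buffer, 0 °C
Reagents that add atoms: none
Why: Oxidative cleavage of the PMB ether by DDQ through the benzylic oxocarbenium ion leaves the silyl ether and the alkene untouched.

Step 21
Reactants: 32 allylic alcohol
Product: 33 tert-butyl{[(Z)-4-chloro-2-methylbut-2-en-1-yl]oxy}dimethylsilane
Conditions: N-chlorosuccinimide, Me2S, CH2Cl2, −20 → 0 °C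
Reagents that add atoms: N-chlorosuccinimide, ClN1C(=O)CCC1=O
Why: Corey–Kim chlorination replaces the primary allylic hydroxyl by SN2 displacement of the alkoxysulfonium ion, without allylic transposition or loss of the Z geometry.

Step 22
Reactants: 27 alkyne; 20 trimethylaluminium; 33 (Z)-allylic chloride
Product: 35 open-chain (1Z,4E,11E,18E)-tetraene (C14-OTBS; C8-OTBS; C13-OPMB; C20-OTBDPS), via alkenylalane 34 (not isolated)
Conditions: 20 (2.5 equiv), Cp2ZrCl2 (0.5 equiv), ClCH2CH2Cl, rt; then 33, Pd(PPh3)4 (5 mol%), THF, rt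
Reagents that add atoms: none
Why: Zirconocene-assisted syn addition of a CH3–Al bond across the terminal alkyne of 27 puts the methyl group on the internal carbon C5 and aluminium on C4, so that C6 and Al are trans in alkenylalane 34. Zerovalent palladium then ionises chloride 33 to an η3-allyl complex over C3–C2–C1, the alkenyl group passes from aluminium to palladium with retention at C4, and reductive elimination joins C4 to the unsubstituted allyl terminus C3; the closest known reaction is the one-pot methylalumination and palladium-catalysed allylation of terminal alkynes, which gives 1,4-dienes from geranyl- and neryl-type chlorides with retention of both geometries. No ring is closed and no stereocentre is formed, and C8 and C15 are remote from the reacting sites. The step needs methyl at C5 with syn delivery, which fixes the E geometry of C4=C5 and is secured by the terminal alkyne and the zirconium catalyst. It also needs coupling at C3 without syn–anti exchange of the allyl ligand, which keeps the Z geometry of C1=C2 and is secured because exchange would require a σ-bond from palladium to the fully substituted C1, a terminus that is also shielded from attack. The silyl and PMB ethers should not react with Me3Al at room temperature, and alkenyl transfer to palladium is much faster than methyl transfer from the excess alane.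

Step 23
Reactants: 35 PMB ether
Product: 36 C13 allylic alcohol
Conditions: DDQ, CH2Cl2/pH 7 buffer, 0 °C
Reagents that add atoms: none
Why: DDQ cleaves only the PMB ether at C13; the three silyl ethers are inert and the buffer protects the skipped diene from acid.

Step 24
Reactants: 36 allylic alcohol
Product: 38 C13 allylic phenyl sulfone, via allylic bromide 37 (not isolated)
Conditions: CBr4, PPh3, CH2Cl2, 0 °C; then PhSO2Na, Bu4NI (cat.), DMF, rt
Reagents that add atoms: sodium benzenesulfinate, [Na+].[O-]S(=O)c1ccccc1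
Why: Appel bromination of the primary allylic alcohol followed by SN2 S-alkylation of benzenesulfinate gives the primary allylic sulfone without transposition.

Step 25
Reactants: 38 sulfone
Product: 39 C14 allylic alcohol
Conditions: camphorsulfonic acid (10 mol%), MeOH/CH2Cl2, 0 °C
Reagents that add atoms: none
Why: Acid-catalysed methanolysis cleaves the primary allylic TBS ether selectively in the presence of the tertiary TBS ether at C8 and the TBDPS ether at C20.

Step 26
Reactants: 39 allylic alcohol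
Product: 40 C14 (Z)-allylic bromide
Conditions: CBr4, PPh3, CH2Cl2, −20 → 0 °C; used at once
Reagents that add atoms: carbon tetrabromide, BrC(Br)(Br)Br
Why: Appel bromination under neutral conditions converts the primary allylic alcohol into the bromide with the Z alkene and the sulfone untouched.

Step 27
Reactants: 40 bromo sulfone
Product: 41 14-membered C13-sulfonyl macrocycle (both C13 epimers)
Conditions: KN(SiMe3)2, THF, 0 °C, slow addition of 40 to a final concentration near 2 mM
Reagents that add atoms: none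
Why: Intramolecular SN2 alkylation of the sulfone-stabilised allylic carbanion at C13 by the primary allylic bromide at C14 under high dilution closes ring A (14-exo-tet); the new C13 centre is of no consequence because the sulfone is removed in step 28.

Step 28
Reactants: 41 macrocyclic sulfone
Product: 42 bis-silyl ether of the target (C8-OTBS; C20-OTBDPS)
Conditions: PdCl2(dppp) (10 mol%), LiBHEt3 (3 equiv), THF, 0 °C
Reagents that add atoms: none
Why: Palladium-catalysed reductive desulfonylation ionises the allylic sulfone to an η3-allyl complex and delivers hydride to the less substituted terminus C13, which keeps the position and E geometry of C11=C12 because the other terminus C11 is fully substituted.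

Step 29
Reactants: 42 bis-silyl ether
Product: 43 target CNP0178561.1
Conditions: Bu4NF (excess), THF, 60 °C
Reagents that add atoms: none
Why: Fluoride cleaves the primary TBDPS ether and, on warming, the tertiary TBS ether under non-acidic conditions, which avoids acid-induced addition of the C8 hydroxyl to the C4=C5 or C11=C12 alkene.

**Compound list**

1 | 2-[(4-methoxybenzyl)oxy]acetaldehyde | COc1ccc(COCC=O)cc1 | starting material
2 | isopropenylmagnesium bromide | CC(=C)[Mg]Br | starting material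
3 | 1-[(4-methoxybenzyl)oxy]-3-methylbut-3-en-2-ol (racemic) | COc1ccc(COCC(O)C(C)=C)cc1 | intermediate
4 | triethyl orthoacetate | CC(OCC)(OCC)OCC | starting material
5 | ethyl (E)-6-[(4-methoxybenzyl)oxy]-4-methylhex-4-enoate | CCOC(=O)CC/C(C)=C/COCc1ccc(OC)cc1 | intermediate
6 | (E)-6-[(4-methoxybenzyl)oxy]-4-methylhex-4-enal | O=CCC/C(C)=C/COCc1ccc(OC)cc1 | intermediate
7 | paraformaldehyde (reacts as formaldehyde) | C=O | starting material
8 | (E)-1-hydroxy-7-[(4-methoxybenzyl)oxy]-5-methylhept-5-en-2-one | OCC(=O)CC/C(C)=C/COCc1ccc(OC)cc1 | intermediate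
9 | (E)-1-[(tert-butyldimethylsilyl)oxy]-7-[(4-methoxybenzyl)oxy]-5-methylhept-5-en-2-one | CC(C)(C)[Si](C)(C)OCC(=O)CC/C(C)=C/COCc1ccc(OC)cc1 | intermediate
10 | 5-bromopent-1-ene | C=CCCCBr | starting material
11 | methacrolein | CC(=C)C=O | starting material
12 | (E)-6-bromo-2-methylhex-2-enal | O=C/C(C)=C/CCCBr | intermediate
13 | (E)-6-bromo-2-methylhex-2-en-1-ol | OC/C(C)=C/CCCBr | intermediate
14 | {[(E)-6-bromo-2-methylhex-2-en-1-yl]oxy}(tert-butyl)diphenylsilane | CC(C)(C)[Si](OC/C(C)=C/CCCBr)(c1ccccc1)c1ccccc1 | intermediate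
15 | {(E)-6-[(tert-butyldiphenylsilyl)oxy]-5-methylhex-4-en-1-yl}triphenylphosphonium bromide | [Br-].CC(C)(C)[Si](OC/C(C)=C/CCC[P+](c1ccccc1)(c1ccccc1)c1ccccc1)(c1ccccc1)c1ccccc1 | intermediate
16 | phosphorus ylide of 15 (C15 ylide carbon) | CC(C)(C)[Si](OC/C(C)=C/CCC=P(c1ccccc1)(c1ccccc1)c1ccccc1)(c1ccccc1)c1ccccc1 | intermediate
17 | (8Z,11E,18E)-triene: TBSO–C7H2–C8(C9–C13 chain)=C15H–C16–C20 chain, C7 cis to C16; C13–OPMB; C20–OTBDPS | CC(C)(C)[Si](C)(C)OC/C(CC/C(C)=C/COCc1ccc(OC)cc1)=C\CC/C=C(\C)CO[Si](c1ccccc1)(c1ccccc1)C(C)(C)C | intermediate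
18 | (8Z,11E,18E)-allylic alcohol (C7–OH) | OC/C(CC/C(C)=C/COCc1ccc(OC)cc1)=C\CC/C=C(\C)CO[Si](c1ccccc1)(c1ccccc1)C(C)(C)C | intermediate
19 | (8R,15S)-C8,C15-epoxy alcohol (C7–OH) | OC[C@@]1(CC/C(C)=C/COCc2ccc(OC)cc2)O[C@H]1CC/C=C(\C)CO[Si](c2ccccc2)(c2ccccc2)C(C)(C)C | intermediate
20 | trimethylaluminium | C[Al](C)C | starting material
21 | (8S,15R)-C7,C8-diol with C15 methyl | OC[C@@](O)([C@H](C)CC/C=C(\C)CO[Si](c1ccccc1)(c1ccccc1)C(C)(C)C)CC/C(C)=C/COCc1ccc(OC)cc1 | intermediate
22 | C7 monotosylate of 21 | Cc1ccc(cc1)S(=O)(=O)OC[C@@](O)([C@H](C)CC/C=C(\C)CO[Si](c1ccccc1)(c1ccccc1)C(C)(C)C)CC/C(C)=C/COCc1ccc(OC)cc1 | intermediate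
23 | (8S,15R)-C7,C8-epoxide | C1[C@@](O1)([C@H](C)CC/C=C(\C)CO[Si](c2ccccc2)(c2ccccc2)C(C)(C)C)CC/C(C)=C/COCc2ccc(OC)cc2 | intermediate
24 | propargyl bromide | C#CCBr | starting material
25 | allenylmagnesium bromide | C=C=C[Mg]Br | intermediate
26 | (8S,15R)-alkynol HC4≡C5–C6H2–C7H2–C8(OH) | C#CCC[C@@](O)([C@H](C)CC/C=C(\C)CO[Si](c1ccccc1)(c1ccccc1)C(C)(C)C)CC/C(C)=C/COCc1ccc(OC)cc1 | intermediate
27 | alkyne precursor (8S,15R): C8–OTBS; C13–OPMB; C20–OTBDPS | C#CCC[C@@](O[Si](C)(C)C(C)(C)C)([C@H](C)CC/C=C(\C)CO[Si](c1ccccc1)(c1ccccc1)C(C)(C)C)CC/C(C)=C/COCc1ccc(OC)cc1 | intermediate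
28 | methyl 2-[bis(2,2,2-trifluoroethoxy)phosphoryl]propanoate | CC(C(=O)OC)P(=O)(OCC(F)(F)F)OCC(F)(F)F | starting material
29 | methyl (Z)-4-[(4-methoxybenzyl)oxy]-2-methylbut-2-enoate | COC(=O)/C(C)=C\COCc1ccc(OC)cc1 | intermediate
30 | (Z)-4-[(4-methoxybenzyl)oxy]-2-methylbut-2-en-1-ol | OC/C(C)=C\COCc1ccc(OC)cc1 | intermediate
31 | tert-butyl{[(Z)-4-[(4-methoxybenzyl)oxy]-2-methylbut-2-en-1-yl]oxy}dimethylsilane | CC(C)(C)[Si](C)(C)OC/C(C)=C\COCc1ccc(OC)cc1 | intermediate
32 | (Z)-4-[(tert-butyldimethylsilyl)oxy]-3-methylbut-2-en-1-ol | CC(C)(C)[Si](C)(C)OC/C(C)=C\CO | intermediate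
33 | tert-butyl{[(Z)-4-chloro-2-methylbut-2-en-1-yl]oxy}dimethylsilane | CC(C)(C)[Si](C)(C)OC/C(C)=C\CCl | intermediate
34 | (E)-alkenylalane: Me2Al on C4, CH3 on C5, C8 and C15 unchanged | C[Al](C)/C=C(\C)CC[C@@](O[Si](C)(C)C(C)(C)C)([C@H](C)CC/C=C(\C)CO[Si](c1ccccc1)(c1ccccc1)C(C)(C)C)CC/C(C)=C/COCc1ccc(OC)cc1 | intermediate
35 | open-chain (1Z,4E,11E,18E)-tetraene (8S,15R): C14–OTBS; C8–OTBS; C13–OPMB; C20–OTBDPS | CC(C)(C)[Si](C)(C)OC/C(C)=C\C/C=C(\C)CC[C@@](O[Si](C)(C)C(C)(C)C)([C@H](C)CC/C=C(\C)CO[Si](c1ccccc1)(c1ccccc1)C(C)(C)C)CC/C(C)=C/COCc1ccc(OC)cc1 | intermediate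
36 | C13 allylic alcohol | CC(C)(C)[Si](C)(C)OC/C(C)=C\C/C=C(\C)CC[C@@](O[Si](C)(C)C(C)(C)C)([C@H](C)CC/C=C(\C)CO[Si](c1ccccc1)(c1ccccc1)C(C)(C)C)CC/C(C)=C/CO | intermediate
37 | C13 allylic bromide | CC(C)(C)[Si](C)(C)OC/C(C)=C\C/C=C(\C)CC[C@@](O[Si](C)(C)C(C)(C)C)([C@H](C)CC/C=C(\C)CO[Si](c1ccccc1)(c1ccccc1)C(C)(C)C)CC/C(C)=C/CBr | intermediate
38 | C13 allylic phenyl sulfone (C14–OTBS) | CC(C)(C)[Si](C)(C)OC/C(C)=C\C/C=C(\C)CC[C@@](O[Si](C)(C)C(C)(C)C)([C@H](C)CC/C=C(\C)CO[Si](c1ccccc1)(c1ccccc1)C(C)(C)C)CC/C(C)=C/CS(=O)(=O)c1ccccc1 | intermediate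
39 | C14 allylic alcohol with C13 sulfone | OC/C(C)=C\C/C=C(\C)CC[C@@](O[Si](C)(C)C(C)(C)C)([C@H](C)CC/C=C(\C)CO[Si](c1ccccc1)(c1ccccc1)C(C)(C)C)CC/C(C)=C/CS(=O)(=O)c1ccccc1 | intermediate
40 | C14 (Z)-allylic bromide with C13 sulfone | BrC/C(C)=C\C/C=C(\C)CC[C@@](O[Si](C)(C)C(C)(C)C)([C@H](C)CC/C=C(\C)CO[Si](c1ccccc1)(c1ccccc1)C(C)(C)C)CC/C(C)=C/CS(=O)(=O)c1ccccc1 | intermediate
41 | 14-membered macrocycle with PhSO2 on C13 (C13 epimers; 8S,15R) | C/C1=C/C/C=C(\C)CC[C@@](O[Si](C)(C)C(C)(C)C)([C@H](C)CC/C=C(\C)CO[Si](c2ccccc2)(c2ccccc2)C(C)(C)C)CC/C(C)=C/C(S(=O)(=O)c2ccccc2)C1 | intermediate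
42 | bis-silyl ether of the target (8R,15R): C8–OTBS; C20–OTBDPS | C/C1=C/C/C=C(\C)CC[C@@](O[Si](C)(C)C(C)(C)C)([C@H](C)CC/C=C(\C)CO[Si](c2ccccc2)(c2ccccc2)C(C)(C)C)CC/C(C)=C/CC1 | intermediate
43 | CNP0178561.1, (1Z,4E,11E,18E; 8R,15R) | C/C1=C/C/C=C(\C)CC[C@@](O)([C@H](C)CC/C=C(\C)CO)CC/C(C)=C/CC1 | target

**Step count**

Total: 29 steps. Longest linear sequence: 20 steps (1–5, 10–16, 22–29).

**Steps most likely to fail**

1. Step 22 (key step). What may go wrong: incomplete carbometallation in the presence of four Lewis-basic oxygens, transfer of methyl instead of alkenyl from the alane mixture to palladium, or partial loss of the allyl geometry during a slow coupling. Fallback, setting out from 27 and returning at 35: the methylalumination is run as in step 22 but quenched with I2 (THF, −30 °C) to give, by way of 34, the (E)-alkenyl iodide F1, which is purified. Iodine–lithium exchange (t-BuLi, 2 equiv, Et2O, −78 °C) gives the alkenyllithium F2, ZnCl2 converts it into the alkenylzinc chloride F3, and Negishi coupling with 33 (Pd(PPh3)4, THF, 0 °C → rt) gives 35. This separates the carbometallation from the coupling and removes Me3Al and zirconium from the coupling flask.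

2. Step 27 (macrocyclisation). What may go wrong: intermolecular alkylation to oligomers, or base-induced 1,4-elimination of HBr across C14–C1=C2–C3 outrunning closure by the stabilised sulfonyl carbanion. Fallback, setting out from 36 and returning at 41: a Hata reaction (PhSSPh, Bu3P, THF) gives the C13 allylic phenyl sulfide F4. Methanolysis (camphorsulfonic acid, MeOH/CH2Cl2, 0 °C) gives the C14 alcohol F5, and PPh3/hexachloroacetone (0 °C) gives the C14 allylic chloride F6. The more reactive thioether-stabilised allyl anion (n-BuLi, DABCO, THF, −78 °C, high dilution) is alkylated α to sulfur to give the macrocyclic sulfide F7. Chemoselective S-oxidation ((NH4)6Mo7O24·4H2O cat., H2O2, EtOH, 0 °C) then gives sulfone 41.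

3. Step 10 (Wittig olefination). What may go wrong: insufficient Z-selectivity in oxaphosphetane formation (the E alkene would give the wrong C8/C15 relationship) or enolisation of ketone 9 by the ylide. Fallback by the Corey–Schlosser β-oxido ylide method, setting out from 5 and 14 and returning at 18: ester 5 is reduced (LiAlH4, Et2O, 0 °C) to the primary alcohol F8, converted (I2, PPh3, imidazole) into the iodide F9 and quaternised (PPh3, MeCN, reflux) to the phosphonium iodide F10. Bromide 14 is oxidised (Me3NO, DMSO, 40 °C) to the aldehyde F11. F10 with n-BuLi (THF, −78 °C) gives the ylide F12, which adds to F11 to give the betaine F13. A second equivalent of n-BuLi gives the β-oxido ylide F14, and paraformaldehyde 7 then gives 18 after loss of Ph3PO, with the new hydroxymethyl group cis to the aldehyde-derived chain. This route needs neither ketone 9 nor steps 3–5, 9 and 11.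

**Further compounds**

F1 | step 22 | (E)-alkenyl iodide (I on C4, CH3 on C5) | I/C=C(\C)CC[C@@](O[Si](C)(C)C(C)(C)C)([C@H](C)CC/C=C(\C)CO[Si](c1ccccc1)(c1ccccc1)C(C)(C)C)CC/C(C)=C/COCc1ccc(OC)cc1
F2 | step 22 | alkenyllithium (Li on C4) | [Li]/C=C(\C)CC[C@@](O[Si](C)(C)C(C)(C)C)([C@H](C)CC/C=C(\C)CO[Si](c1ccccc1)(c1ccccc1)C(C)(C)C)CC/C(C)=C/COCc1ccc(OC)cc1
F3 | step 22 | alkenylzinc chloride (ZnCl on C4) | Cl[Zn]/C=C(\C)CC[C@@](O[Si](C)(C)C(C)(C)C)([C@H](C)CC/C=C(\C)CO[Si](c1ccccc1)(c1ccccc1)C(C)(C)C)CC/C(C)=C/COCc1ccc(OC)cc1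
F4 | step 27 | C13 allylic phenyl sulfide (C14–OTBS) | CC(C)(C)[Si](C)(C)OC/C(C)=C\C/C=C(\C)CC[C@@](O[Si](C)(C)C(C)(C)C)([C@H](C)CC/C=C(\C)CO[Si](c1ccccc1)(c1ccccc1)C(C)(C)C)CC/C(C)=C/CSc1ccccc1
F5 | step 27 | C14 alcohol with C13 phenyl sulfide | OC/C(C)=C\C/C=C(\C)CC[C@@](O[Si](C)(C)C(C)(C)C)([C@H](C)CC/C=C(\C)CO[Si](c1ccccc1)(c1ccccc1)C(C)(C)C)CC/C(C)=C/CSc1ccccc1
F6 | step 27 | C14 (Z)-allylic chloride with C13 phenyl sulfide | ClC/C(C)=C\C/C=C(\C)CC[C@@](O[Si](C)(C)C(C)(C)C)([C@H](C)CC/C=C(\C)CO[Si](c1ccccc1)(c1ccccc1)C(C)(C)C)CC/C(C)=C/CSc1ccccc1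
F7 | step 27 | 14-membered macrocycle with PhS on C13 (C13 epimers) | C/C1=C/C/C=C(\C)CC[C@@](O[Si](C)(C)C(C)(C)C)([C@H](C)CC/C=C(\C)CO[Si](c2ccccc2)(c2ccccc2)C(C)(C)C)CC/C(C)=C/C(Sc2ccccc2)C1
F8 | step 10 | (E)-6-[(4-methoxybenzyl)oxy]-4-methylhex-4-en-1-ol | OCCC/C(C)=C/COCc1ccc(OC)cc1
F9 | step 10 | 1-({[(E)-6-iodo-3-methylhex-2-en-1-yl]oxy}methyl)-4-methoxybenzene | ICCC/C(C)=C/COCc1ccc(OC)cc1
F10 | step 10 | {(E)-6-[(4-methoxybenzyl)oxy]-4-methylhex-4-en-1-yl}triphenylphosphonium iodide | [I-].COc1ccc(COC/C=C(\C)CCC[P+](c2ccccc2)(c2ccccc2)c2ccccc2)cc1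
F11 | step 10 | (E)-6-[(tert-butyldiphenylsilyl)oxy]-5-methylhex-4-enal | O=CCC/C=C(\C)CO[Si](c1ccccc1)(c1ccccc1)C(C)(C)C
F12 | step 10 | phosphorus ylide of F10 (C8 ylide carbon) | COc1ccc(COC/C=C(\C)CCC=P(c2ccccc2)(c2ccccc2)c2ccccc2)cc1
F13 | step 10 | betaine from F12 and F11 (C8 phosphonium, C15 oxide) | [O-]C(CC/C=C(\C)CO[Si](c1ccccc1)(c1ccccc1)C(C)(C)C)C(CC/C(C)=C/COCc1ccc(OC)cc1)[P+](c1ccccc1)(c1ccccc1)c1ccccc1
F14 | step 10 | lithium β-oxido ylide (C8 ylide carbon, C15 lithium alkoxide) | [Li]OC(CC/C=C(\C)CO[Si](c1ccccc1)(c1ccccc1)C(C)(C)C)C(CC/C(C)=C/COCc1ccc(OC)cc1)=P(c1ccccc1)(c1ccccc1)c1ccccc1
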